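**Retrosynthetic overview**

1. The target is the cis-(1S,4S) tetralinol. Its absolute configuration is fixed last, by lipase kinetic resolution of the racemic cis compound.
2. The cis-1,4 relationship comes from a 1-aryl-1,4-epoxy-1,4-dihydronaphthalene. The oxygen bridge holds both C–O bonds on one face, and Pd hydrogenolysis with inversion at the aryl-bearing carbon leaves aryl cis to OH.
3. Key disconnection: the oxabicycle comes from an open-chain keto alcohol and phenyl vinyl sulfoxide. Cyclodehydration to an isobenzofuran and Diels–Alder trapping close the furan ring and carbocycle B in one pot.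
4. The keto alcohol comes from a naphthyllithium (8-methoxy-1-naphthol, para-bromination, O-benzylation) and 7-methoxyphthalide (3-methoxybenzyl alcohol, ortho-lithiation/CO2).
5. Ring order: both aromatic systems are bought; a temporary lactone is made and opened; then the furan ring and ring B form together; the bridge is opened last to leave the tetralin.

Assumption: 8-methoxynaphthalen-1-ol (1) is bought as a catalogue compound (otherwise one extra step from 1,8-dihydroxynaphthalene with MeI/K2CO3).

**Route**

Step 1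
Reactants: 1 8-methoxynaphthalen-1-ol
Product: 2 4-bromo-8-methoxynaphthalen-1-ol
Conditions: NBS (1.0 equiv), MeCN, −20 to 0 °C
Reagents that add atoms: N-bromosuccinimide, O=C1CCC(=O)N1Br
Why: Electrophilic aromatic bromination (SEAr); the hydrogen-bonded naphthol OH is the strongest donor and NBS in MeCN brominates para to it (C4) rather than ortho or in the anisole ring.

Step 2
Reactants: 2 4-bromo-8-methoxynaphthalen-1-ol
Product: 3 1-(benzyloxy)-4-bromo-8-methoxynaphthalene
Conditions: BnBr, K2CO3, DMF, 60 °C
Reagents that add atoms: benzyl bromide, BrCc1ccccc1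
Why: Williamson ether synthesis; benzyl masks the naphthol through the organolithium and acid steps and falls off in the same hydrogenation that opens the bridge.

Step 3
Reactants: 4 (3-methoxyphenyl)methanol
Product: 7 7-methoxy-2-benzofuran-1(3H)-one, via dilithio alkoxide 5 (not isolated), via hydroxy acid 6 (not isolated)
Conditions: n-BuLi (2.2 equiv), TMEDA, Et2O–hexane, 0 °C to rt; CO2, −78 °C; aq. HCl, rt
Reagents that add atoms: carbon dioxide, O=C=O
Why: Directed ortho-metalation; the lithium alkoxide and the methoxy group together direct lithiation to C2, carboxylation gives the hydroxy acid, and this lactonises on acidification.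

Step 4
Reactants: 3 1-(benzyloxy)-4-bromo-8-methoxynaphthalene; 7 7-methoxy-2-benzofuran-1(3H)-one
Product: 10 [4-(benzyloxy)-5-methoxynaphthalen-1-yl][2-(hydroxymethyl)-6-methoxyphenyl]methanone, via aryllithium 8 (not isolated), via lithium lactolate 9 (not isolated)
Conditions: n-BuLi (1.05 equiv), THF, −78 °C; then 7, −78 °C; H2O quench
Reagents that add atoms: none
Why: Bromine–lithium exchange followed by nucleophilic acyl addition to the lactone; the tetrahedral lactolate survives at −78 °C so only one aryl adds, and the quench releases the open-chain keto alcohol with the aryl carbon next to the OMe-bearing ring carbon.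

Step 5
Reactants: 10 [4-(benzyloxy)-5-methoxynaphthalen-1-yl][2-(hydroxymethyl)-6-methoxyphenyl]methanone; 11 phenyl vinyl sulfoxide
Product: 15 racemic (1S,4S)/(1R,4R)-1-[4-(benzyloxy)-5-methoxynaphthalen-1-yl]-8-methoxy-1,4-dihydro-1,4-epoxynaphthalene, via lactol 12 (not isolated), via isobenzofuran 13 (not isolated), via sulfinyl cycloadduct 14 (not isolated)
Conditions: AcOH (1 equiv), PhMe, 70 °C, Ar; then Et3N (2 equiv), 110 °C
Reagents that add atoms: none
Why: Acid-catalysed cyclodehydration (through the lactol) closes the furan ring to a 1-arylisobenzofuran, a Diels–Alder reaction with phenyl vinyl sulfoxide (acetylene equivalent) closes the carbocycle, and thermal sulfoxide syn-elimination gives the bridged alkene; the oxygen bridge locks the two C–O bonds cis (racemic), and regiochemistry is fixed by the phthalide.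

Step 6
Reactants: 15 racemic 1-[4-(benzyloxy)-5-methoxynaphthalen-1-yl]-8-methoxy-1,4-dihydro-1,4-epoxynaphthalene
Product: 17 racemic cis-4-(4-hydroxy-5-methoxynaphthalen-1-yl)-5-methoxy-1,2,3,4-tetrahydronaphthalen-1-ol, via saturated epoxide 16 (not isolated)
Conditions: H2 (1 atm), 10% Pd/C, EtOAc–EtOH, rt, stopped after 3 equiv H2
Reagents that add atoms: none
Why: Heterogeneous hydrogenation saturates the strained alkene and removes the benzyl ether, and Pd hydrogenolysis of the tertiary, doubly benzylic, o-methoxy-activated bridge C–O bond goes with inversion, so H enters anti to the leaving oxygen and the naphthyl group ends cis to the untouched C1 hydroxyl.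

Step 7
Reactants: 17 racemic cis-4-(4-hydroxy-5-methoxynaphthalen-1-yl)-5-methoxy-1,2,3,4-tetrahydronaphthalen-1-ol
Product: 18 (1S,4S)-4-(4-hydroxy-5-methoxynaphthalen-1-yl)-5-methoxy-1,2,3,4-tetrahydronaphthalen-1-ol
Conditions: Novozym 435 (CAL-B), vinyl acetate, MTBE, 35 °C, to about 55% conversion; chromatography
Reagents that add atoms: none
Why: Lipase-catalysed kinetic resolution (Kazlauskas rule); the enzyme acetylates the (1R)-carbinol of the racemate and leaves the (1S,4S)-alcohol, while the phenol is not a substrate, so the unreacted alcohol is the target in high ee at the cost of half the material.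

**Compound list**

1 | 8-methoxynaphthalen-1-ol | COc1cccc2cccc(O)c12 | starting material
2 | 4-bromo-8-methoxynaphthalen-1-ol | COc1cccc2c(Br)ccc(O)c12 | intermediate
3 | 1-(benzyloxy)-4-bromo-8-methoxynaphthalene | COc1cccc2c(Br)ccc(OCc3ccccc3)c12 | intermediate
4 | (3-methoxyphenyl)methanol | COc1cccc(CO)c1 | starting material
5 | lithium (2-lithio-3-methoxyphenyl)methanolate | COc1cccc(CO[Li])c1[Li] | intermediate (not isolated)
6 | 2-(hydroxymethyl)-6-methoxybenzoic acid | COc1cccc(CO)c1C(=O)O | intermediate (not isolated)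
7 | 7-methoxy-2-benzofuran-1(3H)-one (7-methoxyphthalide) | COc1cccc2c1C(=O)OC2 | intermediate
8 | [4-(benzyloxy)-5-methoxynaphthalen-1-yl]lithium | [Li]c1ccc(OCc2ccccc2)c2c(OC)cccc12 | intermediate (not isolated)
9 | lithium 1-[4-(benzyloxy)-5-methoxynaphthalen-1-yl]-7-methoxy-1,3-dihydro-2-benzofuran-1-olate (racemic, stereocentre not specified) | COc1cccc2c1C(O[Li])(c1ccc(OCc3ccccc3)c3c(OC)cccc13)OC2 | intermediate (not isolated)
10 | [4-(benzyloxy)-5-methoxynaphthalen-1-yl][2-(hydroxymethyl)-6-methoxyphenyl]methanone | COc1cccc(CO)c1C(=O)c1ccc(OCc2ccccc2)c2c(OC)cccc12 | intermediate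
11 | phenyl vinyl sulfoxide (racemic at sulfur, not specified) | C=CS(=O)c1ccccc1 | starting material
12 | 1-[4-(benzyloxy)-5-methoxynaphthalen-1-yl]-7-methoxy-1,3-dihydro-2-benzofuran-1-ol (racemic, stereocentre not specified) | COc1cccc2c1C(O)(c1ccc(OCc3ccccc3)c3c(OC)cccc13)OC2 | intermediate (not isolated)
13 | 1-[4-(benzyloxy)-5-methoxynaphthalen-1-yl]-7-methoxy-2-benzofuran | COC1=CC=CC2=COC(c3ccc(OCc4ccccc4)c4c(OC)cccc34)=C12 | intermediate (not isolated)
14 | 1-[4-(benzyloxy)-5-methoxynaphthalen-1-yl]-8-methoxy-2-(phenylsulfinyl)-1,2,3,4-tetrahydro-1,4-epoxynaphthalene (regio- and stereoisomer mixture, one regioisomer drawn without stereodescriptors) | COc1cccc2c1C1(c3ccc(OCc4ccccc4)c4c(OC)cccc34)OC2CC1S(=O)c1ccccc1 | intermediate (not isolated)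
15 | racemic 1-[4-(benzyloxy)-5-methoxynaphthalen-1-yl]-8-methoxy-1,4-dihydro-1,4-epoxynaphthalene, (1S,4S) and (1R,4R) | COc1cccc2c1[C@]1(c3ccc(OCc4ccccc4)c4c(OC)cccc34)O[C@H]2C=C1.COc1cccc2c1[C@@]1(c3ccc(OCc4ccccc4)c4c(OC)cccc34)O[C@@H]2C=C1 | intermediate
16 | racemic 1-[4-(benzyloxy)-5-methoxynaphthalen-1-yl]-8-methoxy-1,2,3,4-tetrahydro-1,4-epoxynaphthalene, (1S,4S) and (1R,4R) | COc1cccc2c1[C@]1(c3ccc(OCc4ccccc4)c4c(OC)cccc34)O[C@H]2CC1.COc1cccc2c1[C@@]1(c3ccc(OCc4ccccc4)c4c(OC)cccc34)O[C@@H]2CC1 | intermediate (not isolated)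
17 | racemic cis-4-(4-hydroxy-5-methoxynaphthalen-1-yl)-5-methoxy-1,2,3,4-tetrahydronaphthalen-1-ol, (1S,4S) and (1R,4R) | COc1cccc2c1[C@H](c1ccc(O)c3c(OC)cccc13)CC[C@@H]2O.COc1cccc2c1[C@@H](c1ccc(O)c3c(OC)cccc13)CC[C@H]2O | intermediate
18 | (1S,4S)-4-(4-hydroxy-5-methoxynaphthalen-1-yl)-5-methoxy-1,2,3,4-tetrahydronaphthalen-1-ol | COc1cccc2c1[C@H](c1ccc(O)c3c(OC)cccc13)CC[C@@H]2O | target

**Summary and risks**

Total steps: 7. Longest linear sequence: 6 (steps 1, 2, 4, 5, 6, 7).

Step 5 is the most exposed step. The isobenzofuran can oligomerise, the sulfoxide is only a moderate dienophile, and alkene 15 can isomerise to a naphthol if acid is still present during the hot elimination stage. The fallback sets out from 3 and comes back at 15. Suzuki–Miyaura coupling of 3 with furan-2-boronic acid (Pd(dppf)Cl2, K2CO3, dioxane–water, 80 °C) gives 2-[4-(benzyloxy)-5-methoxynaphthalen-1-yl]furan F1. CsF in MeCN then releases 3-methoxybenzyne F2 from 2-methoxy-6-(trimethylsilyl)phenyl triflate, and aryne–furan Diels–Alder addition gives 15. In this asynchronous addition the unsubstituted furan carbon should bond first to the aryne carbon meta to OMe, which puts the aryl bridgehead next to the methoxy-bearing carbon; any regioisomer is removed by chromatography.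

Step 6 is the second risk. Hydrogenolysis at the bridgehead may go with retention or through a cation and give trans material, and the C1 benzylic alcohol may be over-reduced. The fallback sets out from 15 and comes back at 17. Diimide (TsNHNH2, NaOAc, aqueous DME, 80 °C) reduces only the strained alkene to give 16, isolated this time. TBSOTf with 2,6-lutidine opens the bridge by silyl-triggered E1 elimination to racemic {4-[4-(benzyloxy)-5-methoxynaphthalen-1-yl]-5-methoxy-1,2-dihydronaphthalen-1-yl}oxy(tert-butyl)dimethylsilane F3. H2 over Pd/C then adds to the alkene anti to the bulky silyl ether and removes the benzyl group, giving racemic cis-4-{4-[(tert-butyldimethylsilyl)oxy]-8-methoxy-1,2,3,4-tetrahydronaphthalen-1-yl}-8-methoxynaphthalen-1-ol F4. TBAF in THF gives 17.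

Step 7 is the third risk. The bulky cis-4-naphthyl group may lower the lipase's rate or selectivity. The fallback sets out from 17 and comes back at 18. Oppenauer oxidation (Al(Ot-Bu)3, acetone–toluene, which tolerates the phenol) gives racemic 4-(4-hydroxy-5-methoxynaphthalen-1-yl)-5-methoxy-3,4-dihydronaphthalen-1(2H)-one F5. Catalyst-controlled reduction with (R)-Me-CBS and BH3·SMe2 (excess, to allow for the phenol) converts both ketone enantiomers into (1S)-alcohols. These are 18 and its diastereomer (1S,4R)-4-(4-hydroxy-5-methoxynaphthalen-1-yl)-5-methoxy-1,2,3,4-tetrahydronaphthalen-1-ol F6, which are separated by chromatography.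

**Further compounds**

F1 | step 5 | 2-[4-(benzyloxy)-5-methoxynaphthalen-1-yl]furan | COc1cccc2c(-c3ccco3)ccc(OCc3ccccc3)c12
F2 | step 5 | 3-methoxybenzyne (generated in the flask) | COC1=CC=CC#C1
F3 | step 6 | racemic {4-[4-(benzyloxy)-5-methoxynaphthalen-1-yl]-5-methoxy-1,2-dihydronaphthalen-1-yl}oxy(tert-butyl)dimethylsilane, (1S) and (1R) | COc1cccc2c1C(c1ccc(OCc3ccccc3)c3c(OC)cccc13)=CC[C@@H]2O[Si](C)(C)C(C)(C)C.COc1cccc2c1C(c1ccc(OCc3ccccc3)c3c(OC)cccc13)=CC[C@H]2O[Si](C)(C)C(C)(C)C
F4 | step 6 | racemic cis-4-{4-[(tert-butyldimethylsilyl)oxy]-8-methoxy-1,2,3,4-tetrahydronaphthalen-1-yl}-8-methoxynaphthalen-1-ol, (1S,4S) and (1R,4R) | COc1cccc2c1[C@H](c1ccc(O)c3c(OC)cccc13)CC[C@@H]2O[Si](C)(C)C(C)(C)C.COc1cccc2c1[C@@H](c1ccc(O)c3c(OC)cccc13)CC[C@H]2O[Si](C)(C)C(C)(C)C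
F5 | step 7 | racemic 4-(4-hydroxy-5-methoxynaphthalen-1-yl)-5-methoxy-3,4-dihydronaphthalen-1(2H)-one, (4S) and (4R) | COc1cccc2c1[C@H](c1ccc(O)c3c(OC)cccc13)CCC2=O.COc1cccc2c1[C@@H](c1ccc(O)c3c(OC)cccc13)CCC2=O
F6 | step 7 | (1S,4R)-4-(4-hydroxy-5-methoxynaphthalen-1-yl)-5-methoxy-1,2,3,4-tetrahydronaphthalen-1-ol | COc1cccc2c1[C@@H](c1ccc(O)c3c(OC)cccc13)CC[C@@H]2O
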